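**Retrosynthetic overview**
1. The last skeletal bond made is the ring A–ring B aryl ester. A 4-O-benzyl ring A acid acylates the free C4–OH of the ring B–ring C didepside benzyl ester, and a single hydrogenolysis then removes both benzyl groups.
2. Feature the plan rests on (ring A numbered from its acyl-bearing carbon C1): the C6–CH3/C1–acyl/C2–OMe edge is the C4/C5/C6 edge of a 6-methoxy-4-methyl-2-pyrone-5-carboxylate. The vicinal pair C3–OMe/C4–OH has the carbon and oxygen pattern of methoxyacetic acid.
3. Ring A is built de novo. Bonds C2–C3 and C4–C5 come from a [4+2] addition of that pyrone to the bis(trimethylsilyl) ketene acetal of methoxyacetic acid, and loss of CO2 and Me3SiOH gives the arene with C4–OH as its only free phenol.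
4. The pyrone is closed from a dimethyl malonate/tert-butyl but-2-ynoate Michael adduct through a vinylketene, so only the former tert-butyl ester carbon can become the lactone carbonyl.
5. Ring order: the pyrone ring forms first, then ring A, which consumes the pyrone ring. Rings B and C are bought as orsellinic acid and joined by carbodiimide coupling.

Key step: step 5

Remark: the target has no stereocentre. The Michael adduct, its acid and its acid chloride are E/Z mixtures whose geometry is erased in the vinylketene, and the bicyclic lactone and cyclohexadiene of the key step are racemic transient species, so all of these are drawn without configuration. tert-Butyl but-2-ynoate is taken as a catalogue compound.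

Step 1
Reactants: 1 dimethyl malonate; 2 tert-butyl but-2-ynoate
Product: 3 1-tert-butyl 3,3-dimethyl 2-methylprop-1-ene-1,3,3-tricarboxylate (E/Z mixture)
Conditions: NaH (1.05 equiv), THF, 0 °C; add 2, reflux; 1 M HCl, 0 °C
Reagents that add atoms: none
Why: Michael addition of the malonate anion to the beta carbon of an alkynoate, in which the adduct rests as a delocalised glutaconate-type anion until the quench, any base-induced alkyne-to-allene shift of 2 leads to the same skeleton, and the tert-butyl ester marks the one carboxyl group destined to become the lactone carbonyl.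

Step 2
Reactants: 3 1-tert-butyl 3,3-dimethyl 2-methylprop-1-ene-1,3,3-tricarboxylate
Product: 4 5-methoxy-4-(methoxycarbonyl)-3-methyl-5-oxopent-2-enoic acid (E/Z mixture)
Conditions: CF3CO2H/CH2Cl2 (1:3), rt; toluene azeotrope
Reagents that add atoms: none
Why: Acidolysis of a tert-butyl ester (E1 loss of isobutene), to which the two methyl esters are inert.

Step 3
Reactants: 4 5-methoxy-4-(methoxycarbonyl)-3-methyl-5-oxopent-2-enoic acid
Product: 7 methyl 6-methoxy-4-methyl-2-oxo-2H-pyran-5-carboxylate, via acid chloride 5 (not isolated), via vinylketene 6 (not isolated)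
Conditions: (COCl)2, cat. DMF, CH2Cl2, 0 °C → rt; evaporate; Et3N (1.1 equiv), CH2Cl2, −20 °C → rt
Reagents that add atoms: oxalyl chloride, O=C(Cl)C(=O)Cl (chlorine of 5 only; no atom of it stays in 7)
Why: Acid chloride formation, 1,4-dehydrochlorination at the acidic malonyl C–H and oxa-6π electrocyclisation of vinylketene 6 onto a cis ester carbonyl (the ketene/2-pyrone valence isomerisation that also turns glutaconyl chlorides into 6-chloro-2-pyrones) should give 7 alone, because both groups on the terminal alkene carbon of 6 are CO2Me (the E/Z mixture converges) and only the activated acyl carbon can become C2 (the isomeric 3-carboxylate cannot form).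

Step 4
Reactants: 8 methoxyacetic acid
Product: 10 2-methoxy-1,1-bis(trimethylsilyloxy)ethene, via dilithium enediolate 9 (not isolated)
Conditions: LiN(i-Pr)2 (2.1 equiv), THF, −78 → 0 °C; Me3SiCl (2.3 equiv), −78 °C → rt; pentane, filtration under Ar, distillation
Reagents that add atoms: chlorotrimethylsilane, C[Si](C)(C)Cl; lithium diisopropylamide, [Li+].CC(C)[N-]C(C)C (lithium of 9 only)
Why: Double O-silylation of a carboxylic acid dianion, the same enediolate silylation that gives tris(trimethylsilyloxy)ethene from glycolic acid, with the alpha substituent favouring O- over C-silylation.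

Step 5
Reactants: 7 methyl 6-methoxy-4-methyl-2-oxo-2H-pyran-5-carboxylate; 10 2-methoxy-1,1-bis(trimethylsilyloxy)ethene
Product: 14 methyl 4-hydroxy-2,3-dimethoxy-6-methylbenzoate, via bicyclic lactone 11 (not isolated), via cyclohexadiene 12 (not isolated), via aryl silyl ether 13 (not isolated)
Conditions: 10 (3 equiv), toluene, sealed tube, 120 °C, Ar; then 1 M HCl, THF, rt
Reagents that add atoms: none
Why: The electron-poor diene of 7 (pyrone C3 to C6, LUMO lowered by the C5 ester and the lactone carbonyl) and the electron-rich alkene 10 combine in an inverse-electron-demand Diels–Alder reaction with a strongly asynchronous transition state, giving the 2-oxabicyclo[2.2.2]octenone 11. Retro-Diels–Alder loss of CO2 from 11 gives cyclohexadiene 12, whose only available 1,2-elimination (C3–H together with one C4–OSiMe3) yields arene 13, and the acid work-up cleaves the aryl silyl ether (and would carry any surviving 12 through its dienone) to phenol 14. The closest known reaction type is the cycloaddition/CO2 extrusion of 3- and 5-alkoxycarbonyl-2-pyrones with 1,1-dimethoxyethene and 1,1,2-trimethoxyethene, which gives alkoxybenzoates. Ring A is closed by an intermolecular [4+2] cycloaddition that forms C2–C3 (pyrone C6 to the CH(OMe) carbon) and C4–C5 (the C(OSiMe3)2 carbon to pyrone C3) in one operation. The selectivity needed is regiochemical: pyrone C6 is beta to the C5 ester and delta to the lactone carbonyl and is the electrophilic terminus, C3 is alpha to a carbonyl and is not, and the HOMO coefficient of 10 is largest at the carbon remote from the two silyloxy groups, so the new methoxy group should end next to C2–OMe and the silyloxy carbon next to C5–H. The stereocentres of 11 and 12 are transient and vanish on aromatisation, so neither endo/exo nor facial control is needed and no stereocentre is left in 14.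

Step 6
Reactants: 14 methyl 4-hydroxy-2,3-dimethoxy-6-methylbenzoate
Product: 15 methyl 4-(benzyloxy)-2,3-dimethoxy-6-methylbenzoate
Conditions: BnBr, K2CO3, DMF, rt
Reagents that add atoms: benzyl bromide, BrCc1ccccc1
Why: Williamson ether synthesis at the only free phenol, which masks C4–OH so that it cannot compete in the later acylation.

Step 7
Reactants: 15 methyl 4-(benzyloxy)-2,3-dimethoxy-6-methylbenzoate
Product: 16 4-(benzyloxy)-2,3-dimethoxy-6-methylbenzoic acid
Conditions: KOH, DMSO/H2O, 90 °C; cold 1 M HCl
Reagents that add atoms: potassium hydroxide, [K+].[OH-]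
Why: BAc2 saponification of a di-ortho-substituted benzoate is driven by poorly solvated hydroxide in aqueous DMSO, the aryl ethers are inert, and cold acidification avoids decarboxylation of the electron-rich acid.

Step 8
Reactants: 17 orsellinic acid (2,4-dihydroxy-6-methylbenzoic acid)
Product: 18 benzyl 2,4-dihydroxy-6-methylbenzoate
Conditions: BnBr, KHCO3, DMF, rt
Reagents that add atoms: benzyl bromide, BrCc1ccccc1
Why: SN2 alkylation of the carboxylate, since KHCO3 deprotonates only the carboxylic acid and room temperature avoids decarboxylation.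

Step 9
Reactants: 18 benzyl 2,4-dihydroxy-6-methylbenzoate
Product: 19 benzyl 4-(tert-butyldimethylsilyloxy)-2-hydroxy-6-methylbenzoate
Conditions: TBSCl (1.05 equiv), imidazole, CH2Cl2, 0 °C
Reagents that add atoms: tert-butyldimethylsilyl chloride, CC(C)(C)[Si](C)(C)Cl
Why: Silylation selects C4–OH because C2–OH is tied up in a hydrogen bond to the ester carbonyl.

Step 10
Reactants: 19 benzyl 4-(tert-butyldimethylsilyloxy)-2-hydroxy-6-methylbenzoate
Product: 20 4-(tert-butyldimethylsilyloxy)-2-hydroxy-6-methylbenzoic acid
Conditions: H2 (1 atm), 10% Pd/C, EtOAc, rt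
Reagents that add atoms: none
Why: Hydrogenolysis of the benzyl ester under neutral conditions leaves the aryl silyl ether untouched.

Step 11
Reactants: 20 4-(tert-butyldimethylsilyloxy)-2-hydroxy-6-methylbenzoic acid; 18 benzyl 2,4-dihydroxy-6-methylbenzoate
Product: 22 benzyl 4-{[4-(tert-butyldimethylsilyloxy)-2-hydroxy-6-methylbenzoyl]oxy}-2-hydroxy-6-methylbenzoate, via O-acylisourea 21 (not isolated)
Conditions: DCC, toluene, rt
Reagents that add atoms: N,N'-dicyclohexylcarbodiimide, C(=NC1CCCCC1)=NC1CCCCC1 (in 21 only; no atom of it stays in 22)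
Why: Carbodiimide esterification as used for depside bonds, in which only the unchelated C4–OH of 18 is nucleophilic enough to be acylated while the hydrogen-bonded C2–OH groups of both partners stay free.

Step 12
Reactants: 22 benzyl 4-{[4-(tert-butyldimethylsilyloxy)-2-hydroxy-6-methylbenzoyl]oxy}-2-hydroxy-6-methylbenzoate
Product: 23 benzyl 4-[(2,4-dihydroxy-6-methylbenzoyl)oxy]-2-hydroxy-6-methylbenzoate (benzyl lecanorate)
Conditions: HF·pyridine, THF, 0 °C
Reagents that add atoms: none
Why: Fluoride cleavage of an aryl silyl ether in a mildly acidic medium, so no phenoxide is formed that could transacylate the depside link.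

Step 13
Reactants: 16 4-(benzyloxy)-2,3-dimethoxy-6-methylbenzoic acid; 23 benzyl 4-[(2,4-dihydroxy-6-methylbenzoyl)oxy]-2-hydroxy-6-methylbenzoate
Product: 25 benzyl 4-{[4-{[4-(benzyloxy)-2,3-dimethoxy-6-methylbenzoyl]oxy}-2-hydroxy-6-methylbenzoyl]oxy}-2-hydroxy-6-methylbenzoate, via mixed anhydride 24 (not isolated)
Conditions: 16, (CF3CO)2O (1.1 equiv), toluene, 0 °C; then 23, rt
Reagents that add atoms: trifluoroacetic anhydride, O=C(OC(=O)C(F)(F)F)C(F)(F)F (trifluoroacetyl group of 24 only; no atom of it stays in 25)
Why: Mixed trifluoroacetic anhydride esterification, in which the electron-rich di-ortho-substituted aroyl group is transferred with acylium character, and of the three hydroxyls of 23 only ring B C4–OH is not hydrogen-bonded to a carbonyl.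

Step 14
Reactants: 25 benzyl 4-{[4-{[4-(benzyloxy)-2,3-dimethoxy-6-methylbenzoyl]oxy}-2-hydroxy-6-methylbenzoyl]oxy}-2-hydroxy-6-methylbenzoate
Product: 26 4-{[4-[(4-hydroxy-2,3-dimethoxy-6-methylbenzoyl)oxy]-2-hydroxy-6-methylbenzoyl]oxy}-2-hydroxy-6-methylbenzoic acid (CNP0319613.0)
Conditions: H2 (1 atm), 10% Pd/C, EtOAc/THF, rt; evaporation below 30 °C
Reagents that add atoms: none
Why: Hydrogenolysis removes the benzyl ether on ring A and the benzyl ester on ring C together, the two aryl ester links are inert, and neutral room-temperature conditions avoid decarboxylation of the salicylic-type acid.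

**Compound list**
1 | dimethyl malonate | COC(=O)CC(=O)OC | starting material
2 | tert-butyl but-2-ynoate | CC#CC(=O)OC(C)(C)C | starting material
3 | 1-tert-butyl 3,3-dimethyl 2-methylprop-1-ene-1,3,3-tricarboxylate (E/Z mixture) | COC(=O)C(C(=O)OC)C(C)=CC(=O)OC(C)(C)C | intermediate
4 | 5-methoxy-4-(methoxycarbonyl)-3-methyl-5-oxopent-2-enoic acid (E/Z mixture) | COC(=O)C(C(=O)OC)C(C)=CC(=O)O | intermediate
5 | dimethyl 2-(4-chloro-4-oxobut-2-en-2-yl)malonate (acid chloride, E/Z mixture, not isolated) | COC(=O)C(C(=O)OC)C(C)=CC(=O)Cl | intermediate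
6 | dimethyl 2-(4-oxobut-3-en-2-ylidene)malonate (vinylketene, not isolated) | COC(=O)C(C(=O)OC)=C(C)C=C=O | intermediate
7 | methyl 6-methoxy-4-methyl-2-oxo-2H-pyran-5-carboxylate | COC(=O)C1=C(OC)OC(=O)C=C1C | intermediate
8 | methoxyacetic acid | COCC(=O)O | starting material
9 | dilithium 2-methoxyethene-1,1-diolate (not isolated) | [Li+].[Li+].COC=C([O-])[O-] | intermediate
10 | 2-methoxy-1,1-bis(trimethylsilyloxy)ethene | COC=C(O[Si](C)(C)C)O[Si](C)(C)C | intermediate
11 | methyl 1,7-dimethoxy-5-methyl-3-oxo-8,8-bis(trimethylsilyloxy)-2-oxabicyclo[2.2.2]oct-5-ene-6-carboxylate (racemic, endo/exo mixture, not isolated) | COC(=O)C1=C(C)C2C(=O)OC1(OC)C(OC)C2(O[Si](C)(C)C)O[Si](C)(C)C | intermediate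
12 | methyl 2,3-dimethoxy-6-methyl-4,4-bis(trimethylsilyloxy)cyclohexa-1,5-diene-1-carboxylate (racemic, not isolated) | COC(=O)C1=C(OC)C(OC)C(O[Si](C)(C)C)(O[Si](C)(C)C)C=C1C | intermediate
13 | methyl 2,3-dimethoxy-6-methyl-4-(trimethylsilyloxy)benzoate (not isolated) | COC(=O)c1c(C)cc(O[Si](C)(C)C)c(OC)c1OC | intermediate
14 | methyl 4-hydroxy-2,3-dimethoxy-6-methylbenzoate | COC(=O)c1c(C)cc(O)c(OC)c1OC | intermediate
15 | methyl 4-(benzyloxy)-2,3-dimethoxy-6-methylbenzoate | COC(=O)c1c(C)cc(OCc2ccccc2)c(OC)c1OC | intermediate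
16 | 4-(benzyloxy)-2,3-dimethoxy-6-methylbenzoic acid | COc1c(OCc2ccccc2)cc(C)c(C(=O)O)c1OC | intermediate
17 | orsellinic acid (2,4-dihydroxy-6-methylbenzoic acid) | Cc1cc(O)cc(O)c1C(=O)O | starting material
18 | benzyl 2,4-dihydroxy-6-methylbenzoate | Cc1cc(O)cc(O)c1C(=O)OCc1ccccc1 | intermediate
19 | benzyl 4-(tert-butyldimethylsilyloxy)-2-hydroxy-6-methylbenzoate | Cc1cc(O[Si](C)(C)C(C)(C)C)cc(O)c1C(=O)OCc1ccccc1 | intermediate
20 | 4-(tert-butyldimethylsilyloxy)-2-hydroxy-6-methylbenzoic acid | Cc1cc(O[Si](C)(C)C(C)(C)C)cc(O)c1C(=O)O | intermediate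
21 | O-acylisourea of 20 and DCC (not isolated) | Cc1cc(O[Si](C)(C)C(C)(C)C)cc(O)c1C(=O)OC(=NC1CCCCC1)NC1CCCCC1 | intermediate
22 | benzyl 4-{[4-(tert-butyldimethylsilyloxy)-2-hydroxy-6-methylbenzoyl]oxy}-2-hydroxy-6-methylbenzoate | Cc1cc(O[Si](C)(C)C(C)(C)C)cc(O)c1C(=O)Oc1cc(C)c(C(=O)OCc2ccccc2)c(O)c1 | intermediate
23 | benzyl 4-[(2,4-dihydroxy-6-methylbenzoyl)oxy]-2-hydroxy-6-methylbenzoate (benzyl lecanorate) | Cc1cc(O)cc(O)c1C(=O)Oc1cc(C)c(C(=O)OCc2ccccc2)c(O)c1 | intermediate
24 | 4-(benzyloxy)-2,3-dimethoxy-6-methylbenzoic trifluoroacetic anhydride (not isolated) | COc1c(OCc2ccccc2)cc(C)c(C(=O)OC(=O)C(F)(F)F)c1OC | intermediate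
25 | benzyl 4-{[4-{[4-(benzyloxy)-2,3-dimethoxy-6-methylbenzoyl]oxy}-2-hydroxy-6-methylbenzoyl]oxy}-2-hydroxy-6-methylbenzoate | COc1c(OCc2ccccc2)cc(C)c(C(=O)Oc2cc(C)c(C(=O)Oc3cc(C)c(C(=O)OCc4ccccc4)c(O)c3)c(O)c2)c1OC | intermediate
26 | 4-{[4-[(4-hydroxy-2,3-dimethoxy-6-methylbenzoyl)oxy]-2-hydroxy-6-methylbenzoyl]oxy}-2-hydroxy-6-methylbenzoic acid (CNP0319613.0) | COc1c(O)cc(C)c(C(=O)Oc2cc(C)c(C(=O)Oc3cc(C)c(C(=O)O)c(O)c3)c(O)c2)c1OC | target

**Total step count:** 14. **Longest linear sequence:** 8 (steps 1, 2, 3, 5, 6, 7, 13, 14).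

**Steps most likely to fail**

Step 5.
- The cycloaddition may be slow, because C6–OMe and C4–CH3 raise the LUMO of the pyrone and crowd the reacting terminus.
- The ketene acetal may be used up first, by protonolysis with the liberated silanol or by thermal O-to-C silyl shift.
- A stepwise addition at pyrone C6 may end in expulsion of methoxide or opening of the lactone instead of ring closure.

The fallback gives up ring construction and puts the C3 oxygen onto a preformed arene. It sets out from 17 and comes back at 15. Orsellinic acid 17 would be esterified (MeI, KHCO3, DMF) to methyl 2,4-dihydroxy-6-methylbenzoate F1. Rieche formylation between the two hydroxyls (Cl2CHOMe, TiCl4, CH2Cl2) would give methyl 3-formyl-2,4-dihydroxy-6-methylbenzoate F2. Benzylation at the less tightly chelated C4–OH (BnBr, K2CO3, acetone) would give methyl 4-(benzyloxy)-3-formyl-2-hydroxy-6-methylbenzoate F3. Dakin oxidation (H2O2, aq NaOH, THF, 0 °C) would convert this to methyl 4-(benzyloxy)-2,3-dihydroxy-6-methylbenzoate F4, and double O-methylation (MeI, K2CO3, DMF) would give 15.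

Step 3.
- The vinylketene may dimerise or oligomerise before it closes.
- Chloride may dealkylate the activated C6–OMe group.
- The acyl-acetal-like pyrone may hydrolyse on work-up or on silica.

The fallback avoids acid chloride and ketene altogether. It sets out from 1 and comes back at 7. Dimethyl malonate 1 would be added to methyl but-2-ynoate (NaOMe, MeOH, reflux; cold HCl) to give trimethyl 2-methylprop-1-ene-1,3,3-tricarboxylate F5. Heated neat at about 190 °C with removal of methanol, F5 should enol-lactonise to 7, the classical thermal route from malonate–alkynoate adducts to 6-alkoxy-2-pyrones. Closure in the opposite sense, onto a malonyl ester, is conceivable there, so the constitution of the pyrone would have to be checked by HMBC before use.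

Step 13.
- Acyl transfer from the hindered acid to the large phenol may stay incomplete.
- Acylation may stray to a chelated hydroxyl.
- The acid medium may scramble the existing depside link by transesterification.

The fallback changes the order of fragment union to A–B first, then C. It sets out from 17 and 16 and comes back at 25. Orsellinic acid 17 would give allyl 2,4-dihydroxy-6-methylbenzoate F6 (allyl bromide, KHCO3, DMF). Acid 16 would be converted with (COCl)2/cat. DMF into 4-(benzyloxy)-2,3-dimethoxy-6-methylbenzoyl chloride F7. This would acylate the C4 phenoxide of F6 (K2CO3, acetone), which is safe because no depside bond is yet present, to give allyl 4-{[4-(benzyloxy)-2,3-dimethoxy-6-methylbenzoyl]oxy}-2-hydroxy-6-methylbenzoate F8. Tsuji–Trost-type deallylation (Pd(PPh3)4, PhSiH3, CH2Cl2) would free 4-{[4-(benzyloxy)-2,3-dimethoxy-6-methylbenzoyl]oxy}-2-hydroxy-6-methylbenzoic acid F9, and DCC coupling of F9 with 18 in toluene would give 25.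

**Further compounds**
F1 | step 5 | methyl 2,4-dihydroxy-6-methylbenzoate | COC(=O)c1c(C)cc(O)cc1O
F2 | step 5 | methyl 3-formyl-2,4-dihydroxy-6-methylbenzoate | COC(=O)c1c(C)cc(O)c(C=O)c1O
F3 | step 5 | methyl 4-(benzyloxy)-3-formyl-2-hydroxy-6-methylbenzoate | COC(=O)c1c(C)cc(OCc2ccccc2)c(C=O)c1O
F4 | step 5 | methyl 4-(benzyloxy)-2,3-dihydroxy-6-methylbenzoate | COC(=O)c1c(C)cc(OCc2ccccc2)c(O)c1O
F5 | step 3 | trimethyl 2-methylprop-1-ene-1,3,3-tricarboxylate (E/Z mixture) | COC(=O)C=C(C)C(C(=O)OC)C(=O)OC
F6 | step 13 | allyl 2,4-dihydroxy-6-methylbenzoate | Cc1cc(O)cc(O)c1C(=O)OCC=C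
F7 | step 13 | 4-(benzyloxy)-2,3-dimethoxy-6-methylbenzoyl chloride | COc1c(OCc2ccccc2)cc(C)c(C(=O)Cl)c1OC
F8 | step 13 | allyl 4-{[4-(benzyloxy)-2,3-dimethoxy-6-methylbenzoyl]oxy}-2-hydroxy-6-methylbenzoate | COc1c(OCc2ccccc2)cc(C)c(C(=O)Oc2cc(C)c(C(=O)OCC=C)c(O)c2)c1OC
F9 | step 13 | 4-{[4-(benzyloxy)-2,3-dimethoxy-6-methylbenzoyl]oxy}-2-hydroxy-6-methylbenzoic acid | COc1c(OCc2ccccc2)cc(C)c(C(=O)Oc2cc(C)c(C(=O)O)c(O)c2)c1OC
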